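The synthesis rests on cutting ring bond C1–C6 (C1 = quaternary carbinol carbon, C7 = its CH2O carbon, C2/C3 = neighbouring oxygenated carbons, C4=C5 = alkene, C6 = remaining allylic carbon). C1 holds both C7 and C6, and C6 adjoins the C4=C5 double bond; tying C7 as a lactone to an oxygen on C4 therefore lines up a C7=C1 ketene acetal with the C4–C5=C6 allyl fragment for a [3,3] shift. One boat Ireland–Claisen step on this six-membered lactone closes the cyclohexene, installs C4=C5 and sets C1 and C6. The precursor is the 6,2-lactone of 3,4-O-isopropylidene-D-galacturonic acid carrying an (E)-4-methoxybenzyl enol ether and a free 5-hydroxyl that is silylated in the flask.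

Key step: step 8

Remark: locants C1–C7 are those defined above (C7, C1, C2, C3, C4, C5 = C6, C5, C4, C3, C2, C1 of D-galacturonic acid); benzyl β-D-galactopyranoside is assumed to be a catalogue compound; C6 with its oxygen can only come from an alkoxymethylene ylide, hence salt 5, and the C1 oxygen is the pyranose ring oxygen until the olefination, so it is left free and silylated only in the key step.

Step 1
Reactants: 1 4-methoxybenzyl alcohol; 2 chloromethyl methyl sulfide
Product: 3 4-methoxybenzyl (methylthio)methyl ether
Conditions: NaH, NaI (cat.), 1,2-dimethoxyethane, 0 °C to rt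
Reagents that add atoms: none
Why: Williamson ether synthesis in which the sodium alkoxide of 1 displaces chloride from the sulfur-activated chloromethyl group under iodide catalysis, with no stereocentre involved.

Step 2
Reactants: 3 4-methoxybenzyl (methylthio)methyl ether
Product: 5 {[(4-methoxybenzyl)oxy]methyl}triphenylphosphonium chloride, via chloromethyl ether 4 (not isolated)
Conditions: SO2Cl2, CH2Cl2, −78 °C; volatiles removed in vacuo; PPh3, toluene, rt
Reagents that add atoms: sulfuryl chloride, O=S(=O)(Cl)Cl; triphenylphosphine, c1ccc(cc1)P(c1ccccc1)c1ccccc1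
Why: Chlorinolysis of the O,S-acetal (S-chlorination, then loss of MeSCl) gives the α-chloro ether 4, which alkylates PPh3 in an SN2 quaternisation to the Wittig salt, with no stereocentre involved.

Step 3
Reactants: 6 benzyl β-D-galactopyranoside
Product: 7 benzyl 3,4-O-isopropylidene-β-D-galactopyranoside
Conditions: Me2C(OMe)2, camphorsulfonic acid (cat.), acetone, rt; Et3N, then MeOH–H2O
Reagents that add atoms: 2,2-dimethoxypropane, COC(C)(C)OC
Why: Acid-catalysed ketal exchange under thermodynamic control places the five-membered ketal on O3/O4, the only cis-vicinal pair of the β-pyranoside (a mixed ketal at O6 is cleaved in the aqueous methanol quench), and no stereocentre is touched.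

Step 4
Reactants: 7 benzyl 3,4-O-isopropylidene-β-D-galactopyranoside
Product: 8 benzyl 3,4-O-isopropylidene-β-D-galactopyranosiduronic acid
Conditions: TEMPO (cat.), PhI(OAc)2, CH2Cl2–H2O, rt
Reagents that add atoms: water, O
Why: Oxoammonium (TEMPO) oxidation with PhI(OAc)2 as terminal oxidant is selective for the primary alcohol and runs through the aldehyde hydrate to the acid, while the secondary 2-OH, the ketal and the glycoside stay intact.

Step 5
Reactants: 8 benzyl 3,4-O-isopropylidene-β-D-galactopyranosiduronic acid
Product: 9 3,4-O-isopropylidene-D-galactopyranuronic acid (lactol; both anomers)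
Conditions: H2 (1 atm), 10% Pd/C, EtOAc–THF, rt
Reagents that add atoms: none
Why: Catalytic hydrogenolysis cleaves only the anomeric benzylic C–O bond, nothing else in 8 being reducible, and frees the hemiacetal whose open-chain aldehyde carbon becomes C5; the ring stereocentres are unchanged.

Step 6
Reactants: 9 3,4-O-isopropylidene-D-galactopyranuronic acid; 5 {[(4-methoxybenzyl)oxy]methyl}triphenylphosphonium chloride
Product: 11 (2S,3S,4R,5S,6E)-2,5-dihydroxy-3,4-(isopropylidenedioxy)-7-[(4-methoxybenzyl)oxy]hept-6-enoic acid, via ylide 10 (not isolated)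
Conditions: 5 (2.5 equiv), KN(SiMe3)2, THF, 0 °C; 9 pre-deprotonated with KN(SiMe3)2 (3 equiv) in THF–DMSO added, 0 °C to rt; NaH2PO4 buffer (pH 6), extraction into EtOAc–Et3N, used crude as the triethylammonium salt
Reagents that add atoms: none
Why: Wittig alkoxymethylenation of a lactol through its open-chain aldehyde, run on the carboxylate so that the proton on C1 stays non-acidic and the ketal oxygen on C2 cannot be eliminated; C6 arrives as an enol ether for which both geometries are expected, the required E isomer being freed from the Z isomer after step 7, and the four sugar stereocentres are carried over unchanged.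

Step 7
Reactants: 11 (2S,3S,4R,5S,6E)-2,5-dihydroxy-3,4-(isopropylidenedioxy)-7-[(4-methoxybenzyl)oxy]hept-6-enoic acid
Product: 12 (3S,4S,5R,6S)-3-hydroxy-4,5-(isopropylidenedioxy)-6-[(E)-2-(4-methoxybenzyloxy)ethenyl]oxan-2-one
Conditions: 2-methyl-6-nitrobenzoic anhydride, Et3N, DMAP (cat.), CH2Cl2, rt, slow addition; chromatography on Et3N-treated silica (Z isomer removed)
Reagents that add atoms: none
Why: Shiina lactonisation, in which the mixed anhydride acylates the C4 hydroxyl under DMAP catalysis to the six-membered lactone, is favoured over intermolecular acylation because the cis-dioxolane holds acid and alcohol together, and its basic medium is tolerated by the acid-labile alkoxy-allyl system (as in the acylation of glycals); no stereocentre changes.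

Step 8
Reactants: 12 (3S,4S,5R,6S)-3-hydroxy-4,5-(isopropylidenedioxy)-6-[(E)-2-(4-methoxybenzyloxy)ethenyl]oxan-2-one
Product: 16 (1S,2R,3R,6R)-1-hydroxy-2,3-(isopropylidenedioxy)-6-[(4-methoxybenzyl)oxy]cyclohex-4-ene-1-carboxylic acid, via silyl ether 13 (not isolated), via ketene acetal 14 (not isolated), via silyl ester 15 (not isolated)
Conditions: Me3SiCl–Et3N (1:1, 6 equiv), KN(SiMe3)2 (2.6 equiv), THF–toluene, −78 °C to rt, then 70 °C; aq. citric acid–THF, rt
Reagents that add atoms: none
Why: The amide base first turns the free C1 hydroxyl into its trimethylsilyl ether and then removes the C1 proton with Me3SiCl already in the flask, so the enolate is trapped as ketene acetal 14 faster than the oxygen on C2 can leave; 14 rearranges in one pericyclic event, the C1–C6 σ bond growing on the same face from which the C4–O bond departs. The closest known reaction type is the Ireland–Claisen ring contraction of alkenyl lactones to cycloalkene carboxylic acids, and ester enolate Claisen rearrangements of glycal esters show that an enol-ether oxygen on the bond-forming allyl terminus is tolerated and even accelerating. The cyclohexene is closed by [3,3]-sigmatropic union of the ketene-acetal carbon with the enol-ether terminus; because C2–C3 tie C1 to C4, only a boat, bicyclo[2.2.2]octane-like transition state is reachable, the emerging C4=C5 bond is necessarily cis, and the cis-fused ketal keeps C2–C3 eclipsed as this geometry asks. C1 is dictated by C4: the alkenyl arm hangs from the lactone face that also carries O2 and O3, bonding is possible only there, so C7 is pushed to the opposite face and O1 ends syn to O2 and O3. C6 follows from the double-bond geometry: in the boat the E-alkoxy group points away from the C2–C3 bridge and finishes syn to C7 and anti to O1, whereas a Z ether would deliver the epimer. The step therefore needs O-silylation to outrun β-elimination, which the internal Me3SiCl quench at −78 °C provides, and a geometrically pure E substrate, which the purification in step 7 provides.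

Step 9
Reactants: 16 (1S,2R,3R,6R)-1-hydroxy-2,3-(isopropylidenedioxy)-6-[(4-methoxybenzyl)oxy]cyclohex-4-ene-1-carboxylic acid
Product: 17 (1S,2R,3R,6R)-1-(hydroxymethyl)-2,3-(isopropylidenedioxy)-6-[(4-methoxybenzyl)oxy]cyclohex-4-en-1-ol
Conditions: LiAlH4, THF, 0 °C to reflux; aqueous NaOH work-up
Reagents that add atoms: none
Why: LiAlH4 reduction of the hindered α-hydroxy acid through its aluminate gives the primary alcohol, the ethers, the ketal and the isolated alkene being inert, and no stereocentre is affected.

Step 10
Reactants: 17 (1S,2R,3R,6R)-1-(hydroxymethyl)-2,3-(isopropylidenedioxy)-6-[(4-methoxybenzyl)oxy]cyclohex-4-en-1-ol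
Product: 18 (1S,2R,3R,6R)-1-(hydroxymethyl)-2,3-(isopropylidenedioxy)cyclohex-4-ene-1,6-diol
Conditions: DDQ, CH2Cl2–pH 7 phosphate buffer, 0 °C to rt
Reagents that add atoms: none
Why: Oxidative cleavage of the 4-methoxybenzyl ether by DDQ (hydride abstraction to the oxocarbenium ion, then hydrolysis by the buffer, whose excess water should intercept the cation before a neighbouring hydroxyl does) frees the C6 hydroxyl with retention, since the C6–O bond is never broken.

Step 11
Reactants: 18 (1S,2R,3R,6R)-1-(hydroxymethyl)-2,3-(isopropylidenedioxy)cyclohex-4-ene-1,6-diol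
Product: 19 [(1S,2R,3R,6R)-6-(benzoyloxy)-1-hydroxy-2,3-(isopropylidenedioxy)cyclohex-4-en-1-yl]methyl benzoate
Conditions: BzCl (2.5 equiv), pyridine, DMAP (cat.), CH2Cl2, 0 °C to rt
Reagents that add atoms: benzoyl chloride, O=C(Cl)c1ccccc1
Why: DMAP-catalysed acylation (nucleophilic acyl substitution) esterifies the primary C7 and the secondary allylic C6 hydroxyls, while the tertiary C1 hydroxyl flanked by three substituted carbons stays free; no C–O bond at a stereocentre is broken.

Step 12
Reactants: 19 [(1S,2R,3R,6R)-6-(benzoyloxy)-1-hydroxy-2,3-(isopropylidenedioxy)cyclohex-4-en-1-yl]methyl benzoate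
Product: 20 [(1R,2R,3R,6R)-6-(benzoyloxy)-1,2,3-trihydroxycyclohex-4-en-1-yl]methyl benzoate
Conditions: AcOH–H2O (4:1), 50 °C
Reagents that add atoms: none
Why: Mild acid-catalysed ketal hydrolysis cleaves at the ketal carbon and so frees O2 and O3 with retention, the benzoates being stable to aqueous acetic acid.

Step 13
Reactants: 20 [(1R,2R,3R,6R)-6-(benzoyloxy)-1,2,3-trihydroxycyclohex-4-en-1-yl]methyl benzoate
Product: 21 [(1R,2R,3R,6R)-3,6-bis(benzoyloxy)-1,2-dihydroxycyclohex-4-en-1-yl]methyl benzoate
Conditions: BzCl (1.05 equiv), pyridine, CH2Cl2, −40 to −20 °C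
Reagents that add atoms: benzoyl chloride, O=C(Cl)c1ccccc1
Why: Kinetic site-selective acylation: the allylic C3 hydroxyl has an sp2 neighbour, whereas the C2 hydroxyl is neopentyl-like beside the fully substituted C1 and the C1 hydroxyl is tertiary, so one equivalent of benzoyl chloride at low temperature should esterify O3 only, with retention at every centre.

Compound list
1 | 4-methoxybenzyl alcohol | COc1ccc(CO)cc1 | starting material
2 | chloromethyl methyl sulfide | CSCCl | starting material
3 | 4-methoxybenzyl (methylthio)methyl ether | COc1ccc(COCSC)cc1 | intermediate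
4 | chloromethyl 4-methoxybenzyl ether (not isolated) | COc1ccc(COCCl)cc1 | intermediate
5 | {[(4-methoxybenzyl)oxy]methyl}triphenylphosphonium chloride | COc1ccc(COC[P+](c2ccccc2)(c2ccccc2)c2ccccc2)cc1.[Cl-] | intermediate
6 | benzyl β-D-galactopyranoside | OC[C@H]1O[C@@H](OCc2ccccc2)[C@H](O)[C@@H](O)[C@H]1O | starting material
7 | benzyl 3,4-O-isopropylidene-β-D-galactopyranoside | OC[C@H]1O[C@@H](OCc2ccccc2)[C@H](O)[C@H]2OC(C)(C)O[C@@H]12 | intermediate
8 | benzyl 3,4-O-isopropylidene-β-D-galactopyranosiduronic acid | OC(=O)[C@H]1O[C@@H](OCc2ccccc2)[C@H](O)[C@H]2OC(C)(C)O[C@@H]12 | intermediate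
9 | 3,4-O-isopropylidene-D-galactopyranuronic acid (lactol, both anomers) | OC(=O)[C@H]1OC(O)[C@H](O)[C@H]2OC(C)(C)O[C@@H]12 | intermediate
10 | {[(4-methoxybenzyl)oxy]methylidene}triphenylphosphorane (ylide, not isolated) | COc1ccc(COC=P(c2ccccc2)(c2ccccc2)c2ccccc2)cc1 | intermediate
11 | (2S,3S,4R,5S,6E)-2,5-dihydroxy-3,4-(isopropylidenedioxy)-7-[(4-methoxybenzyl)oxy]hept-6-enoic acid | OC(=O)[C@@H](O)[C@@H]1OC(C)(C)O[C@@H]1[C@@H](O)/C=C/OCc1ccc(OC)cc1 | intermediate
12 | (3S,4S,5R,6S)-3-hydroxy-4,5-(isopropylidenedioxy)-6-[(E)-2-(4-methoxybenzyloxy)ethenyl]oxan-2-one (ketal oxygens and alkenyl group all cis, 3-OH trans to them) | O=C1[C@@H](O)[C@@H]2OC(C)(C)O[C@@H]2[C@H](/C=C/OCc2ccc(OC)cc2)O1 | intermediate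
13 | O-trimethylsilyl ether of 12 (not isolated) | O=C1[C@@H](O[Si](C)(C)C)[C@@H]2OC(C)(C)O[C@@H]2[C@H](/C=C/OCc2ccc(OC)cc2)O1 | intermediate
14 | cyclic bis(trimethylsilyl) ketene acetal of 12, C7=C1 double bond (not isolated) | C[Si](C)(C)OC1=C(O[Si](C)(C)C)[C@@H]2OC(C)(C)O[C@@H]2[C@H](/C=C/OCc2ccc(OC)cc2)O1 | intermediate
15 | trimethylsilyl ester O-trimethylsilyl ether of 16 (not isolated) | C[Si](C)(C)OC(=O)[C@@]1(O[Si](C)(C)C)[C@@H]2OC(C)(C)O[C@@H]2C=C[C@H]1OCc1ccc(OC)cc1 | intermediate
16 | (1S,2R,3R,6R)-1-hydroxy-2,3-(isopropylidenedioxy)-6-[(4-methoxybenzyl)oxy]cyclohex-4-ene-1-carboxylic acid (O1, O2, O3 cis; O6 trans to O1) | OC(=O)[C@@]1(O)[C@@H]2OC(C)(C)O[C@@H]2C=C[C@H]1OCc1ccc(OC)cc1 | intermediate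
17 | (1S,2R,3R,6R)-1-(hydroxymethyl)-2,3-(isopropylidenedioxy)-6-[(4-methoxybenzyl)oxy]cyclohex-4-en-1-ol | OC[C@@]1(O)[C@@H]2OC(C)(C)O[C@@H]2C=C[C@H]1OCc1ccc(OC)cc1 | intermediate
18 | (1S,2R,3R,6R)-1-(hydroxymethyl)-2,3-(isopropylidenedioxy)cyclohex-4-ene-1,6-diol | OC[C@@]1(O)[C@@H]2OC(C)(C)O[C@@H]2C=C[C@H]1O | intermediate
19 | [(1S,2R,3R,6R)-6-(benzoyloxy)-1-hydroxy-2,3-(isopropylidenedioxy)cyclohex-4-en-1-yl]methyl benzoate | O=C(OC[C@@]1(O)[C@@H]2OC(C)(C)O[C@@H]2C=C[C@H]1OC(=O)c1ccccc1)c1ccccc1 | intermediate
20 | [(1R,2R,3R,6R)-6-(benzoyloxy)-1,2,3-trihydroxycyclohex-4-en-1-yl]methyl benzoate | O=C(OC[C@@]1(O)[C@H](O)[C@H](O)C=C[C@H]1OC(=O)c1ccccc1)c1ccccc1 | intermediate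
21 | [(1R,2R,3R,6R)-3,6-bis(benzoyloxy)-1,2-dihydroxycyclohex-4-en-1-yl]methyl benzoate | O=C(OC[C@@]1(O)[C@H](O)[C@H](OC(=O)c2ccccc2)C=C[C@H]1OC(=O)c1ccccc1)c1ccccc1 | target

Total step count: 13 (two for the Wittig salt, eleven on the main line). Longest linear sequence: 11 steps (6 to 21, steps 3–13).

Steps most likely to fail

Step 6. The process at risk is sluggish olefination of the triply deprotonated, poorly soluble lactol salt, together with unselective formation of both enol-ether geometries and acid-triggered collapse of the alkoxy-allylic alcohol during isolation of the acid. The fallback sets out from lactol acid 9 and builds the E geometry by addition instead of olefination. Ohira–Bestmann homologation (dimethyl (1-diazo-2-oxopropyl)phosphonate, K2CO3, MeOH) should give the acid-stable alkynyl dihydroxy acid F1. Lactonisation as in step 7 should give the ethynyl hydroxy lactone F2. Syn-hydroboration with pinacolborane under Cp2Zr(H)Cl catalysis should give the (E)-alkenylboronate lactone F3. A Chan–Lam etherification of F3 with 4-methoxybenzyl alcohol (Cu(OAc)2, Et3N, molecular sieves, air, rt), which keeps the alkene geometry, comes back to the route at lactone 12 as the E isomer only.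

Step 8. The process at risk is expulsion of the C2 oxygen from the enolate before O-silylation, or ionisation and hydrolysis of the alkoxy-substituted allyl ester, either of which consumes the substrate before the boat is reached. The fallback sets out from 9, follows the preceding fallback as far as the boronate lactone F3 and does not etherify it, so that carbon C6 carries boron instead of oxygen through the rearrangement. Boron-substituted allyl esters are known to undergo ester enolate Claisen rearrangement to allylboronates, so the same silylation, enolisation and [3,3] shift on F3 should give the allylboronate acid F4, with boron on C6 syn to C7 by the same boat. Stereoretentive oxidation (NaBO3·4H2O, THF–H2O) should give the dihydroxy acid F5, and LiAlH4 reduction comes back to the route at triol 18. This removes the ionisable enol-ether and allylic-ester pair; the β-elimination hazard remains and is again met by the internal silyl chloride quench.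

Step 13. The process at risk is insufficient discrimination between the two secondary hydroxyls, or base-induced benzoyl migration between O3 and O2. The fallback sets out from 20 and replaces kinetic acylation by orthoester opening. Trimethyl orthobenzoate with catalytic camphorsulfonic acid in MeCN should bridge the two secondary oxygens as the cyclic orthobenzoate F6, the tertiary hydroxyl being too hindered to take part. Brief treatment with aqueous acetic acid then opens the hemi-orthoester, which is expected to collapse with the ester on the pseudo-axial allylic O3 and the free hydroxyl on equatorial O2, arriving at target 21.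

Further compounds
F1 | step 6 | (2S,3S,4R,5S)-2,5-dihydroxy-3,4-(isopropylidenedioxy)hept-6-ynoic acid | OC(=O)[C@@H](O)[C@@H]1OC(C)(C)O[C@@H]1[C@@H](O)C#C
F2 | step 6 | (3S,4S,5R,6S)-6-ethynyl-3-hydroxy-4,5-(isopropylidenedioxy)oxan-2-one | O=C1[C@@H](O)[C@@H]2OC(C)(C)O[C@@H]2[C@H](C#C)O1
F3 | step 6 | (3S,4S,5R,6S)-3-hydroxy-4,5-(isopropylidenedioxy)-6-[(E)-2-(4,4,5,5-tetramethyl-1,3,2-dioxaborolan-2-yl)ethenyl]oxan-2-one | O=C1[C@@H](O)[C@@H]2OC(C)(C)O[C@@H]2[C@H](/C=C/B2OC(C)(C)C(C)(C)O2)O1
F4 | step 8 | (1S,2R,3R,6R)-1-hydroxy-2,3-(isopropylidenedioxy)-6-(4,4,5,5-tetramethyl-1,3,2-dioxaborolan-2-yl)cyclohex-4-ene-1-carboxylic acid | OC(=O)[C@@]1(O)[C@@H]2OC(C)(C)O[C@@H]2C=C[C@H]1B1OC(C)(C)C(C)(C)O1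
F5 | step 8 | (1S,2R,3R,6R)-1,6-dihydroxy-2,3-(isopropylidenedioxy)cyclohex-4-ene-1-carboxylic acid | OC(=O)[C@@]1(O)[C@@H]2OC(C)(C)O[C@@H]2C=C[C@H]1O
F6 | step 13 | cyclic 2,3-O-(α-methoxybenzylidene) orthoester of 20 | O=C(OC[C@@]1(O)[C@@H]2OC(OC)(c3ccccc3)O[C@@H]2C=C[C@H]1OC(=O)c1ccccc1)c1ccccc1
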